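## Retrosynthetic overview

1. Guajadial C ⇒ one-pot Knoevenagel / hetero-Diels–Alder union of three pieces: a C15 diene, benzaldehyde and 2,4-diformylphloroglucinol. The pyran ring and both new stereocentres are formed last.
2. C15 diene ⇒ Wittig methylenation of a bicyclic enone; ring B ⇒ intramolecular aldol addition and dehydration of a 1,5-diketone built on ring A.
3. Ring A ⇒ ring-closing metathesis and hydrogenation of an acyclic diene-alcohol, whose C6–C7 bond comes from an asymmetric allylboration joining a keto-aldehyde and a γ-isopropylallylboronate.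
4. Keto-aldehyde ⇒ organocatalytic Michael addition (sets C1) of (S)-3-methylhex-4-enal to methyl vinyl ketone; the aldehyde ⇒ Claisen chirality transfer (sets C10) from resolved pent-3-en-2-ol.
5. Diformylphloroglucinol ⇒ resorcinol by O-methylation, meta C–H borylation/oxidation, demethylation and double Vilsmeier formylation. Ring order: aromatic ring (bought), ring A, ring B, pyran ring.

Assumption and notation: commercial racemic pent-3-en-2-ol is taken as the E isomer; terpenoid carbons carry cadinane numbers (C1 ring-fusion CH, C4 future spiro carbon, C5=C6 ring alkene, C7 CH–iPr, C10 CH–Me, C15 exocyclic CH2).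

## Route

Step 1
Reactants: 1 rac-(E)-pent-3-en-2-ol
Product: 2 (2S,3E)-pent-3-en-2-ol
Conditions: vinyl acetate (0.6 equiv), Novozym 435 (immobilised Candida antarctica lipase B), pentane, rt, to about 52% conversion; chromatography
Reagents that add atoms: none
Why: Lipase-catalysed kinetic resolution (Kazlauskas rule) acetylates only the (R)-alcohol, so the (S)-enantiomer that becomes C10 is recovered in high ee.

Step 2
Reactants: 2 (2S,3E)-pent-3-en-2-ol
Product: 4 (3S,4E)-3-methylhex-4-enal, via allyl vinyl ether 3 (not isolated)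
Conditions: ethyl vinyl ether (solvent), Hg(OAc)2 (5 mol %), reflux; evaporate; toluene, 130 °C, sealed tube
Reagents that add atoms: ethyl vinyl ether, C=COCC
Why: Transvinylation followed by Claisen [3,3] rearrangement through a chair transition state with the carbinol methyl equatorial transfers the C–O chirality suprafacially to the new C–C centre (S, future C10) and gives the E-propenyl group (about 9:1 E:Z expected; the minor Z isomer carries the antipodal centre and is removed later as diastereomers).

Step 3
Reactants: 4 (3S,4E)-3-methylhex-4-enal; 5 but-3-en-2-one (methyl vinyl ketone)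
Product: 6 (2R,3R,4E)-3-methyl-2-(3-oxobutyl)hex-4-enal
Conditions: (R)-2-[methoxy(diphenyl)methyl]pyrrolidine (5 mol %), ethyl 3,4-dihydroxybenzoate (20 mol %), neat, 4 °C; used at once
Reagents that add atoms: none
Why: Enamine-mediated organocatalytic Michael addition in which the (R)-diarylprolinol ether shields one enamine face, so the new centre (2R, future C1) is set under catalyst control with the oxobutyl chain in the relationship to C10 that becomes cis on ring A.

Step 4
Reactants: 7 4-methylpent-1-en-3-ol (racemic)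
Product: 8 4,4,5,5-tetramethyl-2-[(2E)-4-methylpent-2-en-1-yl]-1,3,2-dioxaborolane
Conditions: bis(pinacolato)diboron (1.2 equiv), Pd(MeCN)4(BF4)2 (5 mol %), DMSO/MeOH, 50 °C
Reagents that add atoms: bis(pinacolato)diboron, CC1(C)OB(OC1(C)C)B1OC(C)(C)C(C)(C)O1
Why: Palladium-catalysed allylic borylation through an η3-allyl intermediate gives the linear E-allylboronate; the carbinol centre is destroyed, so the racemate is used.

Step 5
Reactants: 6 (2R,3R,4E)-3-methyl-2-(3-oxobutyl)hex-4-enal; 8 4,4,5,5-tetramethyl-2-[(2E)-4-methylpent-2-en-1-yl]-1,3,2-dioxaborolane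
Product: 9 (5R,6R,7E)-5-[(1S,2R)-1-hydroxy-2-(propan-2-yl)but-3-en-1-yl]-6-methylnon-7-en-2-one
Conditions: (R)-TRIP phosphoric acid [(R)-3,3′-bis(2,4,6-triisopropylphenyl)-1,1′-binaphthyl-2,2′-diyl hydrogen phosphate] (5 mol %), 4 Å MS, toluene, −30 °C; aq. NaHCO3
Reagents that add atoms: none
Why: Chiral-phosphoric-acid-catalysed allylboration through a closed chair transition state, in which the E-boronate gives the anti adduct and the (R)-acid directs attack to the Re face of the aldehyde in concert with the Felkin–Anh preference, fixing C7 (R here); the C6 carbinol is oxidised later and the ketone does not react.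

Step 6
Reactants: 9 (5R,6R,7E)-5-[(1S,2R)-1-hydroxy-2-(propan-2-yl)but-3-en-1-yl]-6-methylnon-7-en-2-one
Product: 10 4-[(1R,2R,5R,6S)-6-hydroxy-2-methyl-5-(propan-2-yl)cyclohex-3-en-1-yl]butan-2-one
Conditions: second-generation Grubbs catalyst RuCl2(=CHPh)(PCy3)(H2IMes) (5 mol %), CH2Cl2 (0.01 M), 40 °C
Reagents that add atoms: none
Why: Ring-closing metathesis between the vinyl and propenyl groups closes six-membered ring A with loss of propene and touches no stereocentre.

Step 7
Reactants: 10 4-[(1R,2R,5R,6S)-6-hydroxy-2-methyl-5-(propan-2-yl)cyclohex-3-en-1-yl]butan-2-one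
Product: 11 4-[(1R,2R,3S,6R)-2-hydroxy-6-methyl-3-(propan-2-yl)cyclohexyl]butan-2-one
Conditions: H2 (1 atm), PtO2 (5 mol %), EtOAc, rt
Reagents that add atoms: none
Why: Catalytic hydrogenation of the isolated cis-disubstituted ring alkene, with PtO2 chosen to limit double-bond migration that could scramble the allylic centres C7 and C10.

Step 8
Reactants: 11 4-[(1R,2R,3S,6R)-2-hydroxy-6-methyl-3-(propan-2-yl)cyclohexyl]butan-2-one
Product: 12 (2R,3R,6S)-3-methyl-2-(3-oxobutyl)-6-(propan-2-yl)cyclohexan-1-one
Conditions: (n-Pr4N)RuO4 (5 mol %), N-methylmorpholine N-oxide (1.5 equiv), 4 Å MS, CH2Cl2, rt; short silica plug, used at once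
Reagents that add atoms: none
Why: Ley–Griffith oxidation under neutral conditions turns the C6 carbinol into the ring ketone without epimerising the flanking C1 and C7 centres (the C1 side chain is cis to the C10 methyl and would equilibrate under base).

Step 9
Reactants: 12 (2R,3R,6S)-3-methyl-2-(3-oxobutyl)-6-(propan-2-yl)cyclohexan-1-one
Product: 13 (4aR,5R,8S)-8a-hydroxy-5-methyl-8-(propan-2-yl)octahydronaphthalen-2(1H)-one (mixture of 8a epimers)
Conditions: LDA [LiN(iPr)2] (1.05 equiv), THF, −78 °C → −40 °C; AcOH, −78 °C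
Reagents that add atoms: none
Why: Kinetic deprotonation of the methyl ketone CH3 and intramolecular aldol addition (6-enolexo) onto the ring ketone closes ring B before the hindered tertiary α-centres of the ring ketone can enolise; the new carbinol configuration is irrelevant.

Step 10
Reactants: 13 (4aR,5R,8S)-8a-hydroxy-5-methyl-8-(propan-2-yl)octahydronaphthalen-2(1H)-one
Product: 15 (4aR,5R,8S)-5-methyl-8-(propan-2-yl)-4,4a,5,6,7,8-hexahydronaphthalen-2(3H)-one, via tertiary mesylate 14 (not isolated)
Conditions: MsCl (1.5 equiv), Et3N, DMAP (cat.), CH2Cl2, 0 °C; then DBU, rt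
Reagents that add atoms: none
Why: Mesylation of the aldol hydroxyl and E1cB elimination through the C4 ketone enolate can only give the conjugated C5=C6 enone, and C1 and C7 are not α to a carbonyl at this stage.

Step 11
Reactants: 15 (4aR,5R,8S)-5-methyl-8-(propan-2-yl)-4,4a,5,6,7,8-hexahydronaphthalen-2(3H)-one
Product: 16 (1S,4R,4aR)-4-methyl-7-methylidene-1-(propan-2-yl)-1,2,3,4,4a,5,6,7-octahydronaphthalene
Conditions: Ph3PCH3Br (1.6 equiv), KOtBu (1.5 equiv), THF, 0 °C → rt; pentane filtration, used promptly
Reagents that add atoms: methyltriphenylphosphonium bromide, C[P+](c1ccccc1)(c1ccccc1)c1ccccc1.[Br-]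
Why: Wittig methylenation of the enone carbonyl (1,2-addition) gives the 1,3-diene, and a slight excess of phosphonium salt at 0 °C avoids γ-deprotonation at C1 or C7.

Step 12
Reactants: 17 resorcinol
Product: 18 1,3-dimethoxybenzene
Conditions: MeI (2.5 equiv), K2CO3 (3 equiv), acetone, reflux
Reagents that add atoms: iodomethane, CI
Why: Williamson ether synthesis masks both phenols so the ring can undergo C–H borylation.

Step 13
Reactants: 18 1,3-dimethoxybenzene
Product: 19 2-(3,5-dimethoxyphenyl)-4,4,5,5-tetramethyl-1,3,2-dioxaborolane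
Conditions: bis(pinacolato)diboron (1.0 equiv), [Ir(OMe)(cod)]2 (1.5 mol %), 4,4′-di-tert-butyl-2,2′-bipyridine (3 mol %), THF, 80 °C
Reagents that add atoms: bis(pinacolato)diboron, CC1(C)OB(OC1(C)C)B1OC(C)(C)C(C)(C)O1
Why: Iridium-catalysed aromatic C–H borylation is sterically controlled and goes to the only position that is meta to both methoxy groups.

Step 14
Reactants: 19 2-(3,5-dimethoxyphenyl)-4,4,5,5-tetramethyl-1,3,2-dioxaborolane
Product: 20 3,5-dimethoxyphenol
Conditions: 30% aq. H2O2, 1 M aq. NaOH (1.1 equiv), THF, 0 °C → rt; then 1 M HCl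
Reagents that add atoms: hydrogen peroxide, OO
Why: Oxidation of the aryl boronate by hydroperoxide (1,2-aryl shift from boron to oxygen) installs the third oxygen.

Step 15
Reactants: 20 3,5-dimethoxyphenol
Product: 21 phloroglucinol (benzene-1,3,5-triol)
Conditions: BBr3 (3 equiv), CH2Cl2, −78 °C → rt; H2O
Reagents that add atoms: none
Why: Lewis-acid ether cleavage by BBr3 removes both methyl groups as bromomethane.

Step 16
Reactants: 21 phloroglucinol
Product: 23 2,4,6-trihydroxybenzene-1,3-dicarbaldehyde (2,4-diformylphloroglucinol), via bis(iminium) salt 22 (not isolated)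
Conditions: POCl3 (2.2 equiv), DMF (2.2 equiv), EtOAc, 0 °C → rt; then H2O, 60 °C
Reagents that add atoms: N,N-dimethylformamide, CN(C)C=O; water, O
Why: Double Vilsmeier–Haack formylation of the very electron-rich ring, limited to two positions by stoichiometry and by deactivation after the second iminium group.

Step 17
Reactants: 16 (1S,4R,4aR)-4-methyl-7-methylidene-1-(propan-2-yl)-1,2,3,4,4a,5,6,7-octahydronaphthalene; 23 2,4,6-trihydroxybenzene-1,3-dicarbaldehyde; 24 benzaldehyde
Product: 26 Guajadial C, via o-quinone methide 25 (not isolated)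
Conditions: ethylenediammonium diacetate (20 mol %), 1,4-dioxane, 60 °C; preparative HPLC
Reagents that add atoms: none
Why: Domino Knoevenagel condensation / inverse-electron-demand hetero-Diels–Alder reaction: the exocyclic CH2 of the diene bonds to the benzylic carbon and the carbonyl oxygen closes on C4 (allyl-stabilised), giving the spiro-chroman; face and endo/exo selectivity are not expected to be high, so the (4S, benzylic R) isomer is separated from its diastereomers.

## Compound list

1 | rac-(E)-pent-3-en-2-ol | C/C=C/C(C)O | starting material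
2 | (2S,3E)-pent-3-en-2-ol | C/C=C/[C@H](C)O | intermediate
3 | (2E,4S)-4-(ethenyloxy)pent-2-ene | C/C=C/[C@H](C)OC=C | intermediate (not isolated)
4 | (3S,4E)-3-methylhex-4-enal | C/C=C/[C@@H](C)CC=O | intermediate
5 | but-3-en-2-one | CC(=O)C=C | starting material
6 | (2R,3R,4E)-3-methyl-2-(3-oxobutyl)hex-4-enal | C/C=C/[C@@H](C)[C@H](C=O)CCC(C)=O | intermediate
7 | 4-methylpent-1-en-3-ol (racemic) | C=CC(O)C(C)C | starting material
8 | 4,4,5,5-tetramethyl-2-[(2E)-4-methylpent-2-en-1-yl]-1,3,2-dioxaborolane | CC(C)/C=C/CB1OC(C)(C)C(C)(C)O1 | intermediate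
9 | (5R,6R,7E)-5-[(1S,2R)-1-hydroxy-2-(propan-2-yl)but-3-en-1-yl]-6-methylnon-7-en-2-one | C/C=C/[C@@H](C)[C@@H](CCC(C)=O)[C@H](O)[C@@H](C=C)C(C)C | intermediate
10 | 4-[(1R,2R,5R,6S)-6-hydroxy-2-methyl-5-(propan-2-yl)cyclohex-3-en-1-yl]butan-2-one | CC(C)[C@@H]1C=C[C@@H](C)[C@@H](CCC(C)=O)[C@@H]1O | intermediate
11 | 4-[(1R,2R,3S,6R)-2-hydroxy-6-methyl-3-(propan-2-yl)cyclohexyl]butan-2-one | CC(C)[C@@H]1CC[C@@H](C)[C@@H](CCC(C)=O)[C@@H]1O | intermediate
12 | (2R,3R,6S)-3-methyl-2-(3-oxobutyl)-6-(propan-2-yl)cyclohexan-1-one | CC(C)[C@@H]1CC[C@@H](C)[C@@H](CCC(C)=O)C1=O | intermediate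
13 | (4aR,5R,8S)-8a-hydroxy-5-methyl-8-(propan-2-yl)octahydronaphthalen-2(1H)-one (8a epimers) | CC(C)[C@@H]1CC[C@@H](C)[C@H]2CCC(=O)CC12O | intermediate
14 | (4aR,5R,8S)-5-methyl-7-oxo-8-... 8a-methanesulfonate of 13, i.e. (4aR,5R,8S)-5-methyl-2-oxo-8-(propan-2-yl)octahydronaphthalen-8a(1H)-yl methanesulfonate | CC(C)[C@@H]1CC[C@@H](C)[C@H]2CCC(=O)CC12OS(C)(=O)=O | intermediate (not isolated)
15 | (4aR,5R,8S)-5-methyl-8-(propan-2-yl)-4,4a,5,6,7,8-hexahydronaphthalen-2(3H)-one | CC(C)[C@@H]1CC[C@@H](C)[C@H]2CCC(=O)C=C12 | intermediate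
16 | (1S,4R,4aR)-4-methyl-7-methylidene-1-(propan-2-yl)-1,2,3,4,4a,5,6,7-octahydronaphthalene | CC(C)[C@@H]1CC[C@@H](C)[C@H]2CCC(=C)C=C12 | intermediate
17 | resorcinol | Oc1cccc(O)c1 | starting material
18 | 1,3-dimethoxybenzene | COc1cccc(OC)c1 | intermediate
19 | 2-(3,5-dimethoxyphenyl)-4,4,5,5-tetramethyl-1,3,2-dioxaborolane | COc1cc(OC)cc(c1)B1OC(C)(C)C(C)(C)O1 | intermediate
20 | 3,5-dimethoxyphenol | COc1cc(O)cc(OC)c1 | intermediate
21 | phloroglucinol | Oc1cc(O)cc(O)c1 | intermediate
22 | 2,4-bis[(dimethyliminio)methyl]benzene-1,3,5-triol dichloride | C[N+](C)=Cc1c(O)cc(O)c(C=[N+](C)C)c1O.[Cl-].[Cl-] | intermediate (not isolated)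
23 | 2,4,6-trihydroxybenzene-1,3-dicarbaldehyde | O=Cc1c(O)cc(O)c(C=O)c1O | intermediate
24 | benzaldehyde | O=Cc1ccccc1 | starting material
25 | 5-benzylidene-2,4-dihydroxy-6-oxocyclohexa-1,3-diene-1,3-dicarbaldehyde (o-quinone methide) | O=CC1=C(O)C(C=O)=C(O)C(=Cc2ccccc2)C1=O | intermediate (not isolated)
26 | Guajadial C | CC(C)[C@@H]1CC[C@@H](C)[C@H]2CC[C@@]3(C=C12)C[C@H](c1ccccc1)c1c(O)c(C=O)c(O)c(C=O)c1O3 | target

## Step count and risks

Total steps: 17. Longest linear sequence: 11 steps (1, 2, 3, 5, 6, 7, 8, 9, 10, 11, 17).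

Steps most likely to fail:

Step 5. The γ-isopropyl boronate and the α-branched aldehyde are both hindered, so the catalysed allylboration may be slow or give incomplete control at C7. Fallback: starting from 6, switch from boron and Brønsted-acid catalysis to a chromium-mediated Barbier (Nozaki–Hiyama) allylation. (E)-1-Bromo-4-methylpent-2-ene and CrCl2 in THF at 0 °C generate (E)-(4-methylpent-2-en-1-yl)chromium dichloride F1 (trivalent chromium). F1 adds only to the aldehyde of 6, through a chair transition state that gives the anti adduct whatever the allyl geometry and with Felkin sense. This returns to the route at 9; minor C6/C7 isomers are removed after ring closure at 10.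

Step 9. The ring ketone of 12 carries the C1 side chain cis to the C10 methyl, the less stable arrangement, so any enolate equilibration or retro-aldol epimerises C1; LDA may also enolise unselectively. Fallback: starting from 12, avoid a free enolate in the ring-forming step. Trap the kinetic methyl-ketone enolate at −78 °C (LDA with TMSCl present) as (2R,3R,6S)-3-methyl-6-(propan-2-yl)-2-{3-[(trimethylsilyl)oxy]but-3-en-1-yl}cyclohexan-1-one F2. Then close ring B by an intramolecular Mukaiyama aldol addition with TiCl4 in CH2Cl2 at −78 °C, which is irreversible at that temperature. This returns to the route at 13.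

Step 17. The three-component reaction may give a low yield and a mixture of face and endo/exo isomers, and acid or heat can isomerise diene 16. Fallback: starting from 23, separate o-quinone methide formation from the cycloaddition. Condense 23 with 24 and morpholine in EtOH at rt to the isolable Mannich base 2,4,6-trihydroxy-5-[morpholin-4-yl(phenyl)methyl]benzene-1,3-dicarbaldehyde F3. Then warm F3 with 16 in toluene at 50–70 °C (optionally with a chiral phosphoric acid to bias the diene face), so that loss of morpholine releases 25 slowly under neutral, water-free conditions in the presence of excess diene. This returns to the route at 26.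

## Further compounds

F1 | step 5 | (E)-(4-methylpent-2-en-1-yl)chromium dichloride | CC(C)/C=C/C[Cr](Cl)Cl
F2 | step 9 | (2R,3R,6S)-3-methyl-6-(propan-2-yl)-2-{3-[(trimethylsilyl)oxy]but-3-en-1-yl}cyclohexan-1-one | CC(C)[C@@H]1CC[C@@H](C)[C@@H](CCC(=C)O[Si](C)(C)C)C1=O
F3 | step 17 | 2,4,6-trihydroxy-5-[morpholin-4-yl(phenyl)methyl]benzene-1,3-dicarbaldehyde (racemic) | O=Cc1c(O)c(C(N2CCOCC2)c2ccccc2)c(O)c(C=O)c1O
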